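**Plan**

1. Retrosynthesis (2-oxaspiro[4.5]decane numbering of the target): after removal of the acetate, both carbonyl carbons are excised as CO by cutting O2–C3, C3–C4, C5–C6 and C6–C7. This opens the lactone and the cyclohexenone together to the acyclic (Z)-iodo dienol 16.
2. Enabling feature: ketone C6 is bonded directly to spiro C5, and lactone carbonyl C3 reaches C5 through C4H2. C5=C4 can therefore be a 1,1-disubstituted alkene lying between an alkenyl iodide (the C7=C8 side, six-membered ring) and the allylic hydroxyl on C1 (five-membered ring).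
3. 16 is cut at C1–C5 (alkenyl bromide 12 + enal 6) and at C9–C10 (2-bromoallyl metal + ynal 9). The iodoalkene is carried as a silyl alkyne until the chain is complete, because an alkenyl iodide would not survive the Ni/Cr coupling.
4. Forward: 2-bromoallylation of 9, silylation, Ni/Cr coupling with 6, alkyne to (Z)-iodoalkene, then one Pd/CO cascade closes the cyclohexenone first and the γ-lactone second. Desilylation and acetylation finish.
5. Stereochemistry: C9 from a boron-controller-directed allylation, C1 from a ligand-controlled Ni/Cr coupling, spiro C5 by substrate control in the ring closure. The E,E-diene comes from geranyl acetate and an ene reaction, the cis-enone from diimide reduction of an iodoalkyne.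

Key step: step 11

Numbering: acyclic compounds use the trideca-chain locants of 16 (C3 silyloxy carbinol, C5 methylidene carbon, C6 free carbinol); these become C9, C5 and C1 of the spirocycle.

Assumption: the (S,S)-diazaborolidine controller (step 6) and the (S)-sulfonamide–oxazoline ligand (step 8) are taken to be the antipodes that deliver the Si faces required; if either induces the opposite sense, its mirror image is used and nothing else changes.

**Route**

Step 1
Reactants: 1 geranyl acetate
Product: 3 (2E,5E)-7-hydroxy-3,7-dimethylocta-2,5-dien-1-yl acetate, via tertiary allylic hydroperoxide 2 (not isolated)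
Conditions: O2, hν, tetraphenylporphyrin (cat.), CH2Cl2, 0 °C; then PPh3, 0 °C to rt
Reagents that add atoms: oxygen, O=O
Why: Schenck ene reaction in which singlet oxygen attacks the electron-rich remote trisubstituted alkene (the 2,3-alkene is deactivated by the allylic acetate), abstraction of a C5 hydrogen gives the tertiary hydroperoxide with a new E-alkene, PPh3 reduces it in the same flask, and the regioisomeric secondary alcohol from methyl abstraction is to be removed by chromatography.

Step 2
Reactants: 3 (2E,5E)-7-hydroxy-3,7-dimethylocta-2,5-dien-1-yl acetate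
Product: 4 (2E,5E)-3,7-dimethyl-7-(triethylsilyloxy)octa-2,5-dien-1-yl acetate
Conditions: TESOTf, 2,6-lutidine, CH2Cl2, −78 to 0 °C
Reagents that add atoms: triethylsilyl trifluoromethanesulfonate, CC[Si](CC)(CC)OS(=O)(=O)C(F)(F)F
Why: Silyl triflate silylation under lutidine buffering is the standard way to cap a hindered tertiary alcohol, and the acetate is inert.

Step 3
Reactants: 4 (2E,5E)-3,7-dimethyl-7-(triethylsilyloxy)octa-2,5-dien-1-yl acetate
Product: 5 (2E,5E)-3,7-dimethyl-7-(triethylsilyloxy)octa-2,5-dien-1-ol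
Conditions: K2CO3, MeOH, 0 °C to rt
Reagents that add atoms: none
Why: Base-catalysed transesterification removes the primary acetate while the tertiary TES ether should be stable to carbonate in methanol.

Step 4
Reactants: 5 (2E,5E)-3,7-dimethyl-7-(triethylsilyloxy)octa-2,5-dien-1-ol
Product: 6 (2E,5E)-3,7-dimethyl-7-(triethylsilyloxy)octa-2,5-dienal
Conditions: MnO2, CH2Cl2, rt
Reagents that add atoms: none
Why: MnO2 oxidation is selective for allylic alcohols, and its neutral conditions should keep the 2E geometry and leave the skipped diene out of conjugation.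

Step 5
Reactants: 7 2,3-dibromopropene
Product: 8 (2-bromoallyl)tributylstannane
Conditions: Bu3SnH, LDA, THF, 0 °C; then 7, −78 °C
Reagents that add atoms: tributyltin hydride (used as Bu3SnLi), CCCC[SnH](CCCC)CCCC
Why: SN2 displacement of the allylic bromide by tributylstannyllithium at low temperature, where the vinylic bromide does not react.

Step 6
Reactants: 8 (2-bromoallyl)tributylstannane; 9 3-(trimethylsilyl)prop-2-ynal
Product: 11 (3S)-5-bromo-1-(trimethylsilyl)hex-5-en-1-yn-3-ol, via 2-bromoallyl diazaborolidine 10 (not isolated)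
Conditions: (1S,2S)-TsNHCH(Ph)CH(Ph)NHTs, BBr3, CH2Cl2, 0 °C to rt, then evaporation; 8, CH2Cl2, rt; 9, −78 °C; pH 7 buffer
Reagents that add atoms: none
Why: Corey-type allylation with a chiral B-bromodiazaborolidine, in which tin-to-boron SE2′ transmetallation gives allylborane 10 and this adds to the ynal through a chair six-membered transition state at −78 °C, the C2-symmetric bis-sulfonamide directing the 2-bromoallyl group to the Si face of 9 to set 3S.

Step 7
Reactants: 11 (3S)-5-bromo-1-(trimethylsilyl)hex-5-en-1-yn-3-ol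
Product: 12 (3S)-5-bromo-3-(tert-butyldimethylsilyloxy)-1-(trimethylsilyl)hex-5-en-1-yne
Conditions: TBSCl, imidazole, DMF, rt
Reagents that add atoms: tert-butyldimethylsilyl chloride, CC(C)(C)[Si](C)(C)Cl
Why: Standard imidazole-promoted silylation of a secondary propargylic alcohol, which leaves the stereocentre untouched.

Step 8
Reactants: 12 (3S)-5-bromo-3-(tert-butyldimethylsilyloxy)-1-(trimethylsilyl)hex-5-en-1-yne; 6 (2E,5E)-3,7-dimethyl-7-(triethylsilyloxy)octa-2,5-dienal
Product: 14 (3S,6R,7E,10E)-3-(tert-butyldimethylsilyloxy)-8,12-dimethyl-5-methylidene-12-(triethylsilyloxy)-1-(trimethylsilyl)trideca-7,10-dien-1-yn-6-ol, via alkenylchromium(III) species 13 (not isolated)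
Conditions: CrCl2 (3 equiv), (S)-N-[2-(4-isopropyl-4,5-dihydrooxazol-2-yl)-6-methylphenyl]methanesulfonamide (3.3 equiv), Et3N, NiCl2 (cat.), THF, rt; aqueous sodium serinate work-up
Reagents that add atoms: none
Why: Asymmetric Nozaki–Hiyama–Kishi coupling in which Ni inserts into the C–Br bond, transmetallation gives alkenylchromium 13, and this adds 1,2 to the enal with the chiral sulfonamide–oxazoline ligand on Cr directing attack to the Si face of 6 to set 6R, while the remote C3 centre, the silyl ethers and the silyl alkyne should not interfere.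

Step 9
Reactants: 14 (3S,6R,7E,10E)-3-(tert-butyldimethylsilyloxy)-8,12-dimethyl-5-methylidene-12-(triethylsilyloxy)-1-(trimethylsilyl)trideca-7,10-dien-1-yn-6-ol
Product: 15 (3S,6R,7E,10E)-3-(tert-butyldimethylsilyloxy)-1-iodo-8,12-dimethyl-5-methylidene-12-(triethylsilyloxy)trideca-7,10-dien-1-yn-6-ol
Conditions: NIS, AgNO3 (cat.), DMF, rt, dark
Reagents that add atoms: N-iodosuccinimide, O=C1CCC(=O)N1I
Why: Silver-catalysed desilylative iodination, in which Ag(I) turns the alkynylsilane into a silver acetylide that NIS iodinates, under neutral conditions that should spare the alkenes, the silyl ethers and the free bis-allylic alcohol.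

Step 10
Reactants: 15 (3S,6R,7E,10E)-3-(tert-butyldimethylsilyloxy)-1-iodo-8,12-dimethyl-5-methylidene-12-(triethylsilyloxy)trideca-7,10-dien-1-yn-6-ol
Product: 16 (1Z,3S,6R,7E,10E)-3-(tert-butyldimethylsilyloxy)-1-iodo-8,12-dimethyl-5-methylidene-12-(triethylsilyloxy)trideca-1,7,10-trien-6-ol
Conditions: 2-nitrobenzenesulfonyl hydrazide (NBSH), Et3N, THF–i-PrOH, rt
Reagents that add atoms: none
Why: Diimide reduction, in which concerted syn delivery of two hydrogens to the 1-iodoalkyne, which is much more reactive towards diimide than the 1,1-di-, 1,2-di- and trisubstituted alkenes, should give the (Z)-iodoalkene.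

Step 11
Reactants: 16 (1Z,3S,6R,7E,10E)-3-(tert-butyldimethylsilyloxy)-1-iodo-8,12-dimethyl-5-methylidene-12-(triethylsilyloxy)trideca-1,7,10-trien-6-ol
Product: 20 (1R,5R,9S)-9-(tert-butyldimethylsilyloxy)-1-[(1E,4E)-2,6-dimethyl-6-(triethylsilyloxy)hepta-1,4-dien-1-yl]-2-oxaspiro[4.5]dec-7-ene-3,6-dione, via alkenoyl-palladium iodide 17 (not isolated), via neopentyl-type alkylpalladium iodide 18 (not isolated), via homologated acylpalladium iodide 19 (not isolated)
Conditions: PdCl2(PPh3)2 (5 mol %), CO (40 atm), Et3N, MeCN–benzene (1:1), 90 °C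
Reagents that add atoms: carbon monoxide (two molecules), [C-]#[O+]
Why: Pd(0) inserts into the (Z)-alkenyl C–I bond and takes up CO to give alkenoyl-Pd 17, which adds syn across the C5 methylidene (6-exo-trig acylpalladation) to close the cyclohexenone with its cis-enone in place; the resulting alkyl-Pd 18 has no β-hydrogen, so it inserts a second CO to give 19, and the neighbouring secondary hydroxyl attacks this acyl-Pd (5-exo-trig acyl substitution) to close the γ-lactone and release Pd(0), with Et3N taking up HI. The closest known reaction type is the cyclic acylpalladation–carbonylative esterification cascade of alkenyl iodides carrying a tethered 1,1-disubstituted alkene, terminated here by an internal rather than an external alcohol. The only new stereocentre, the spiro carbon, is set by substrate control: in a half-chair transition state the C3 silyloxy group and the bulky carbinol arm on the alkene carbon should both be pseudoequatorial with the small Pd-bearing =CH2 pseudoaxial, which puts the carbinol carbon cis to the silyloxy group and gives 5R; the adjacent allylic carbinol centre is a second, untested influence. The step needs CO insertion ahead of direct carbopalladation (secured by high CO pressure and by the strain of a cyclopentene closure through an endocyclic alkenyl-Pd), ring closure ahead of capture of 17 by the hydroxyl (that capture would need a seven-membered lactone), and a second carbonylation instead of β-hydride loss (secured by the quaternary carbon just formed). The two carbinol centres are not touched, and the Z geometry of the iodide is what allows the ring to close.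

Step 12
Reactants: 20 (1R,5R,9S)-9-(tert-butyldimethylsilyloxy)-1-[(1E,4E)-2,6-dimethyl-6-(triethylsilyloxy)hepta-1,4-dien-1-yl]-2-oxaspiro[4.5]dec-7-ene-3,6-dione
Product: 21 (1R,5R,9S)-9-hydroxy-1-[(1E,4E)-6-hydroxy-2,6-dimethylhepta-1,4-dien-1-yl]-2-oxaspiro[4.5]dec-7-ene-3,6-dione
Conditions: HF·pyridine, pyridine, THF, 0 °C to rt
Reagents that add atoms: none
Why: Fluoride-mediated desilylation buffered with pyridine should cleave the secondary TBS and tertiary TES ethers without ionising the allylic alcohols or opening the lactone.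

Step 13
Reactants: 21 (1R,5R,9S)-9-hydroxy-1-[(1E,4E)-6-hydroxy-2,6-dimethylhepta-1,4-dien-1-yl]-2-oxaspiro[4.5]dec-7-ene-3,6-dione
Product: 22 (+)-miliusane XVII, (1R,5R,9S)-1-[(1E,4E)-6-hydroxy-2,6-dimethylhepta-1,4-dien-1-yl]-3,6-dioxo-2-oxaspiro[4.5]dec-7-en-9-yl acetate
Conditions: Ac2O, pyridine, DMAP (cat.), CH2Cl2, 0 °C
Reagents that add atoms: acetic anhydride, CC(=O)OC(C)=O
Why: Nucleophile-catalysed acylation should acetylate the secondary allylic alcohol much faster than the hindered tertiary one, and the product cannot eliminate acetate because the adjacent ring CH2 is not acidic.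

**Compound list**

1 | geranyl acetate | CC(=O)OC/C=C(\C)CCC=C(C)C | starting material
2 | (2E,5E)-7-hydroperoxy-3,7-dimethylocta-2,5-dien-1-yl acetate | CC(=O)OC/C=C(\C)C/C=C/C(C)(C)OO | intermediate
3 | (2E,5E)-7-hydroxy-3,7-dimethylocta-2,5-dien-1-yl acetate | CC(=O)OC/C=C(\C)C/C=C/C(C)(C)O | intermediate
4 | (2E,5E)-3,7-dimethyl-7-(triethylsilyloxy)octa-2,5-dien-1-yl acetate | CC(=O)OC/C=C(\C)C/C=C/C(C)(C)O[Si](CC)(CC)CC | intermediate
5 | (2E,5E)-3,7-dimethyl-7-(triethylsilyloxy)octa-2,5-dien-1-ol | OC/C=C(\C)C/C=C/C(C)(C)O[Si](CC)(CC)CC | intermediate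
6 | (2E,5E)-3,7-dimethyl-7-(triethylsilyloxy)octa-2,5-dienal | O=C/C=C(\C)C/C=C/C(C)(C)O[Si](CC)(CC)CC | intermediate
7 | 2,3-dibromopropene | C=C(Br)CBr | starting material
8 | (2-bromoallyl)tributylstannane | C=C(Br)C[Sn](CCCC)(CCCC)CCCC | intermediate
9 | 3-(trimethylsilyl)prop-2-ynal | C[Si](C)(C)C#CC=O | starting material
10 | (4S,5S)-2-(2-bromoallyl)-4,5-diphenyl-1,3-bis(p-tolylsulfonyl)-1,3,2-diazaborolidine | C=C(Br)CB1N(S(=O)(=O)c2ccc(C)cc2)[C@@H](c2ccccc2)[C@H](c2ccccc2)N1S(=O)(=O)c1ccc(C)cc1 | intermediate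
11 | (3S)-5-bromo-1-(trimethylsilyl)hex-5-en-1-yn-3-ol | C[Si](C)(C)C#C[C@@H](O)CC(Br)=C | intermediate
12 | (3S)-5-bromo-3-(tert-butyldimethylsilyloxy)-1-(trimethylsilyl)hex-5-en-1-yne | C[Si](C)(C)C#C[C@@H](O[Si](C)(C)C(C)(C)C)CC(Br)=C | intermediate
13 | alkenylchromium(III) dichloride derived from 12 (chiral ligand omitted) | C[Si](C)(C)C#C[C@@H](O[Si](C)(C)C(C)(C)C)CC(=C)[Cr](Cl)Cl | intermediate
14 | (3S,6R,7E,10E)-3-(tert-butyldimethylsilyloxy)-8,12-dimethyl-5-methylidene-12-(triethylsilyloxy)-1-(trimethylsilyl)trideca-7,10-dien-1-yn-6-ol | C[Si](C)(C)C#C[C@@H](O[Si](C)(C)C(C)(C)C)CC(=C)[C@H](O)/C=C(\C)C/C=C/C(C)(C)O[Si](CC)(CC)CC | intermediate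
15 | (3S,6R,7E,10E)-3-(tert-butyldimethylsilyloxy)-1-iodo-8,12-dimethyl-5-methylidene-12-(triethylsilyloxy)trideca-7,10-dien-1-yn-6-ol | IC#C[C@@H](O[Si](C)(C)C(C)(C)C)CC(=C)[C@H](O)/C=C(\C)C/C=C/C(C)(C)O[Si](CC)(CC)CC | intermediate
16 | (1Z,3S,6R,7E,10E)-3-(tert-butyldimethylsilyloxy)-1-iodo-8,12-dimethyl-5-methylidene-12-(triethylsilyloxy)trideca-1,7,10-trien-6-ol | I/C=C\[C@@H](O[Si](C)(C)C(C)(C)C)CC(=C)[C@H](O)/C=C(\C)C/C=C/C(C)(C)O[Si](CC)(CC)CC | intermediate
17 | (Z)-alkenoyl-palladium(II) iodide from 16 after the first CO insertion (phosphines omitted) | I[Pd]C(=O)/C=C\[C@@H](O[Si](C)(C)C(C)(C)C)CC(=C)[C@H](O)/C=C(\C)C/C=C/C(C)(C)O[Si](CC)(CC)CC | intermediate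
18 | cyclohexenone-bearing neopentyl-type alkylpalladium(II) iodide (phosphines omitted) | CC(C)(C)[Si](C)(C)O[C@@H]1C=CC(=O)[C@](C[Pd]I)([C@H](O)/C=C(\C)C/C=C/C(C)(C)O[Si](CC)(CC)CC)C1 | intermediate
19 | acylpalladium(II) iodide after the second CO insertion (phosphines omitted) | CC(C)(C)[Si](C)(C)O[C@@H]1C=CC(=O)[C@](CC(=O)[Pd]I)([C@H](O)/C=C(\C)C/C=C/C(C)(C)O[Si](CC)(CC)CC)C1 | intermediate
20 | (1R,5R,9S)-9-(tert-butyldimethylsilyloxy)-1-[(1E,4E)-2,6-dimethyl-6-(triethylsilyloxy)hepta-1,4-dien-1-yl]-2-oxaspiro[4.5]dec-7-ene-3,6-dione | CC(C)(C)[Si](C)(C)O[C@@H]1C=CC(=O)[C@@]2(CC(=O)O[C@@H]2/C=C(\C)C/C=C/C(C)(C)O[Si](CC)(CC)CC)C1 | intermediate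
21 | (1R,5R,9S)-9-hydroxy-1-[(1E,4E)-6-hydroxy-2,6-dimethylhepta-1,4-dien-1-yl]-2-oxaspiro[4.5]dec-7-ene-3,6-dione | O[C@@H]1C=CC(=O)[C@@]2(CC(=O)O[C@@H]2/C=C(\C)C/C=C/C(C)(C)O)C1 | intermediate
22 | (+)-miliusane XVII | CC(=O)O[C@@H]1C=CC(=O)[C@@]2(CC(=O)O[C@@H]2/C=C(\C)C/C=C/C(C)(C)O)C1 | target

**Step count and risks**

Total step count: 13. Longest linear sequence: 10 steps (steps 1–4 and 8–13, from geranyl acetate).

Steps most likely to fail:

Step 11. The free C6 hydroxyl may intercept the alkenoyl-palladium before the ring closes, carbopalladation may occur without CO uptake, or the hydroxyl may steer palladium to the wrong alkene face. The fallback divides the cascade into the established intermolecular termination followed by a separate lactonisation. It sets out from 16, which is silylated at C6 (TESOTf, 2,6-lutidine) to give the tris-silyl ether F1. The same Pd/CO/Et3N conditions with added MeOH should then close the cyclohexenone and end in methanolysis of the second acyl-palladium to give the keto ester F2. HF·pyridine removes all three silyl groups and the freed γ-hydroxy ester lactonises (PPTS if needed), so the fallback rejoins the route at 21.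

Step 8. Ligand control at C6 may be poor, or the alkenyl bromide may be sluggish towards Ni/Cr. The fallback moves the stereocontrol from C–C bond formation to carbonyl reduction. It sets out from 12, which undergoes Br/Li exchange (t-BuLi, Et2O, −78 °C) to the alkenyllithium F3. This adds to enal 6 to give the C6-epimeric carbinol mixture F4, which MnO2 oxidises to the cross-conjugated dienone F5. Reduction with (S)-Me-CBS and catecholborane at −78 °C, in which the α-branched alkenyl group should act as the large substituent, rejoins the route at 14.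

Step 10. Diimide may also saturate the methylidene or disubstituted alkenes, or reduce the iodoalkene further. The fallback fixes the cis geometry before iodine is introduced. It sets out from 14, which K2CO3/MeOH converts into the terminal alkyne F6. Rh-catalysed trans-hydroboration with pinacolborane ([Rh(cod)Cl]2, P(i-Pr)3, Et3N) should give the (Z)-alkenylboronate F7, and NaOH followed by I2 replaces boron by iodine with retention. The fallback rejoins the route at 16 and bypasses steps 9 and 10.

**Further compounds**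

F1 | step 11 | (1Z,3S,6R,7E,10E)-3-(tert-butyldimethylsilyloxy)-1-iodo-8,12-dimethyl-5-methylidene-6,12-bis(triethylsilyloxy)trideca-1,7,10-triene | I/C=C\[C@@H](O[Si](C)(C)C(C)(C)C)CC(=C)[C@H](O[Si](CC)(CC)CC)/C=C(\C)C/C=C/C(C)(C)O[Si](CC)(CC)CC
F2 | step 11 | methyl 2-{(1R,5S)-5-(tert-butyldimethylsilyloxy)-1-[(1R,2E,5E)-3,7-dimethyl-1,7-bis(triethylsilyloxy)octa-2,5-dien-1-yl]-2-oxocyclohex-3-en-1-yl}acetate | CC(C)(C)[Si](C)(C)O[C@@H]1C=CC(=O)[C@](CC(=O)OC)([C@H](O[Si](CC)(CC)CC)/C=C(\C)C/C=C/C(C)(C)O[Si](CC)(CC)CC)C1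
F3 | step 8 | alkenyllithium from 12, (4S)-4-(tert-butyldimethylsilyloxy)-6-(trimethylsilyl)hex-1-en-5-yn-2-yllithium | C[Si](C)(C)C#C[C@@H](O[Si](C)(C)C(C)(C)C)CC(=C)[Li]
F4 | step 8 | C6-epimeric mixture of 14, (3S,6RS) | C[Si](C)(C)C#C[C@@H](O[Si](C)(C)C(C)(C)C)CC(=C)C(O)/C=C(\C)C/C=C/C(C)(C)O[Si](CC)(CC)CC
F5 | step 8 | (3S,7E,10E)-3-(tert-butyldimethylsilyloxy)-8,12-dimethyl-5-methylidene-12-(triethylsilyloxy)-1-(trimethylsilyl)trideca-7,10-dien-1-yn-6-one | C[Si](C)(C)C#C[C@@H](O[Si](C)(C)C(C)(C)C)CC(=C)C(=O)/C=C(\C)C/C=C/C(C)(C)O[Si](CC)(CC)CC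
F6 | step 10 | (3S,6R,7E,10E)-3-(tert-butyldimethylsilyloxy)-8,12-dimethyl-5-methylidene-12-(triethylsilyloxy)trideca-7,10-dien-1-yn-6-ol | C#C[C@@H](O[Si](C)(C)C(C)(C)C)CC(=C)[C@H](O)/C=C(\C)C/C=C/C(C)(C)O[Si](CC)(CC)CC
F7 | step 10 | (1Z,3S,6R,7E,10E)-3-(tert-butyldimethylsilyloxy)-8,12-dimethyl-5-methylidene-1-(4,4,5,5-tetramethyl-1,3,2-dioxaborolan-2-yl)-12-(triethylsilyloxy)trideca-1,7,10-trien-6-ol | CC1(C)OB(/C=C\[C@@H](O[Si](C)(C)C(C)(C)C)CC(=C)[C@H](O)/C=C(\C)C/C=C/C(C)(C)O[Si](CC)(CC)CC)OC1(C)C
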